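Every part of the substrate charged stands at any moment as substrate, as target or as something past target, so the three shares keep one total. In the north run at 8.00 min, the part past target already holds 92.7%.

all flasks: gas phase 2.6 mM (held)
- north: substrate 0.025 M; run made earlier
- south-east: substrate 0.038 M; run made earlier
- flask: substrate 0.050 M; time 8.0 min

- north (time / min: target / %, substrate / %): 0.500: 8.8, 87.0; 1.33: 19.4, 62.3; 2.50: 22.7, 35.9; 4.00: 20.2, 16.5; 6.00: 12.3, 5.4; 8.00: 5.5, 1.8; 10.0: 1.8, 0
- south-east (time / min: target / %, substrate / %): 0.500: 7.6, 89.6; 1.33: 12.8, 68.6; 2.50: 16.3, 42.1; 4.00: 16.9, 20.1; 6.00: 11.4, 6.3; 8.00: 6.4, 2.1; 10.0: 2.7, 1.0

(scatter of a reading: 0.5 percentage points)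

- at the start none of the gas phase is in solution

- grey: doubling the transfer coefficient of the gas phase, all else as stated
- blue: doubling the saturation concentration of gas phase, all else as stated

* amount of target at 8.0 min, in percent of the substrate charged
* the change that raises the amount of target at 8.0 min, in percent of the substrate charged most ("none" if none brings more than 2 percentage points) (grey / blue / none)
* amount of target at 8.0 min, in percent of the substrate charged, after grey

Target climbs while it is made faster than it is passed on, and at its top the two rates are equal (the maximum of an intermediate). Target share over substrate share serves as a rough clock for how far a run stands from that point. The highest target readings give 0.841 at 4.00 min in the south-east run and 0.632 at 2.50 min in the north run. The turning ratio R, target share over substrate share at the highest target reading, is taken from the south-east run, charged closer to the flask; it shifts from run to run, so it is a coarse mark and no constant.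

For more gas to pay at 8.0 min, the run with more gas per substrate would have to read higher at that time, by over 2 percentage points. At 4.00 min the north run, with less substrate under the same gas, does read more target than the south-east run, 20.2% against 16.9%. At 8.00 min the order has turned, 5.5% against 6.4%, with a scatter of 0.5 points on each reading. The runs hold 1.8% and 2.1% substrate at that time, and continuing that step to 0.050 M gives 2.38%. With target near the south-east 6.4%, the flask's ratio would be about 2.69, above R, as the south-east run reads after its highest target reading. By this reckoning the flask lies on its falling side, and grey and blue, both raising the gas supply, are expected to bring it down, with no gain above 2 points.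

The forecast gives 7.2%, then 5.5% after grey, and none as the best change, since in its words “the target is on its decaying tail”.

The flask gives 6.24%, and 2.57% after grey; grey moves it by −3.7 points and blue by −5.7 points, so the best change is none.

    gas phase ⇌ dissolved gas, rate k1*(csat - [dissolved gas]) (kL = 0.0700 /s)
    substrate + dissolved gas → target (k = 5.80 /M/s)
    dissolved gas + target → over-reacted product (k = 5.40 /M/s)
    2 dissolved gas → self-condensation product (k = 6.40 /M/s)
    substrate + target → side product (k = 0.420 /M/s)

At 8.00 min the flask's ratio is 2.76, above R, and the neighbour charged with 0.013 M of substrate reads 5.22 with 4.81% target. At 3.27 min the flask uses target 1.5 times as fast in the step to side product as in the step to over-reacted product. At 8.00 min the flask holds 64.8% side product, which counts as two, against 26.7% over-reacted product.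

All runs stem from a simulated flask with constants of no real substance; the scatter is artificial.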